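Ring C is cut at O1–C2 and C3–C4. A ring A salicylaldehyde brings O1 as its phenol and C4 as its formyl carbon; a ring B β-nitrostyrene brings C2 and, as the carbon bearing nitrogen, C3. The key step exploits the α-ketol of ring C (C4 carbonyl beside hydroxylated C3), held between ring A and the aryl-bearing C2: one amine-mediated oxa-Michael/Henry condensation joins both halves and closes the pyran as a 3-nitro-2H-chromene, a masked flavonol that alkaline peroxide unveils. The precursors are a salicylaldehyde whose only free hydroxyl sits between the formyl group and the 1,1-dimethylallyl carbon, and the fully substituted nitrovinyl chromene; the other phenols are allyl ethers, removable without acid.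

Key step: step 10

Remark: the phenols that must survive to the end are carried as allyl ethers and unmasked last with zerovalent palladium, because the chromene, the prenyl group and the 1,1-dimethylallyl group beside a free phenol are acid-sensitive; the target has no stereocentre.

Abbreviation: ArB = 2,2-dimethyl-5-(3-methylbut-2-en-1-yl)-8-(prop-2-en-1-yloxy)-2H-chromen-6-yl (the protected ring B group). Atom labels O1, C2, C3, C4 follow flavonol numbering.

**Ring A aldehyde**

Step 1
Reactants: 1 2,4,6-trihydroxybenzaldehyde; 2 prenyl bromide (1-bromo-3-methylbut-2-ene)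
Product: 3 2,6-dihydroxy-4-[(3-methylbut-2-en-1-yl)oxy]benzaldehyde
Conditions: K2CO3 (1.0 equiv), acetone, 0 °C to rt
Reagents that add atoms: none
Why: Williamson etherification, in which the 4-hydroxyl (para to the formyl group and the only one not hydrogen-bonded to it) is the most acidic and is ionised first by one equivalent of carbonate, so O-alkylation should occur there and give a mirror-symmetric ether.

Step 2
Reactants: 3 2,6-dihydroxy-4-[(3-methylbut-2-en-1-yl)oxy]benzaldehyde
Product: 5 2,4,6-trihydroxy-3-(2-methylbut-3-en-2-yl)benzaldehyde, via ortho-dienone 4 (not isolated)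
Conditions: PhNEt2, 170 °C, argon
Reagents that add atoms: none
Why: Aromatic Claisen rearrangement, in which the [3,3] shift delivers the allyl unit with inversion to either of the two equivalent ortho carbons to give dienone 4, and since the para carbon carries the formyl group no productive onward shift is open, so tautomerisation should give a single 1,1-dimethylallyl phenol.

Step 3
Reactants: 5 2,4,6-trihydroxy-3-(2-methylbut-3-en-2-yl)benzaldehyde
Product: 6 2-hydroxy-3-(2-methylbut-3-en-2-yl)-4,6-bis(prop-2-en-1-yloxy)benzaldehyde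
Conditions: allyl bromide (2.1 equiv), K2CO3 (2.2 equiv), acetone, 50 °C
Reagents that add atoms: allyl bromide (3-bromoprop-1-ene), C=CCBr
Why: Williamson etherification under chelation and steric control, in which the unchelated 4-hydroxyl and then the C6 hydroxyl flanked by a ring hydrogen should be alkylated, while the C2 hydroxyl, wedged between the formyl group and the quaternary carbon and held in the tighter hydrogen bond, should stay free (regiochemistry to be confirmed by HMBC and NOE before use).

**Ring B nitrostyrene**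

Step 4
Reactants: 7 2-bromo-4,5-dimethoxybenzaldehyde
Product: 8 2-bromo-4,5-dihydroxybenzaldehyde
Conditions: BBr3, CH2Cl2, −78 °C to rt; then H2O
Reagents that add atoms: none
Why: Lewis-acid cleavage of both aryl methyl ethers by BBr3 (demethylation), placed before any alkene is present, with the aldehyde and the aryl bromide tolerating the reagent.

Step 5
Reactants: 8 2-bromo-4,5-dihydroxybenzaldehyde; 9 3-chloro-3-methylbut-1-yne
Product: 10 2-bromo-5-hydroxy-4-[(2-methylbut-3-yn-2-yl)oxy]benzaldehyde
Conditions: K2CO3 (1.1 equiv), KI, CuI (cat.), acetone, 50 °C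
Reagents that add atoms: none
Why: Copper-assisted O-alkylation of a phenoxide by a tertiary propargylic chloride, in which one equivalent of carbonate ionises the more acidic 4-hydroxyl para to the formyl group, so the ether should form there and leave the 5-hydroxyl free.

Step 6
Reactants: 10 2-bromo-5-hydroxy-4-[(2-methylbut-3-yn-2-yl)oxy]benzaldehyde
Product: 12 5-bromo-8-hydroxy-2,2-dimethyl-2H-chromene-6-carbaldehyde, via allenylphenol 11 (not isolated)
Conditions: PhNEt2, 160 °C, argon
Reagents that add atoms: none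
Why: Propargyl Claisen rearrangement to C3, the only free carbon ortho to the ether oxygen, should give allenylphenol 11 after tautomerisation, and its 1,5-hydrogen shift followed by oxa-6π electrocyclisation should close the 2,2-dimethylpyran.

Step 7
Reactants: 12 5-bromo-8-hydroxy-2,2-dimethyl-2H-chromene-6-carbaldehyde; 13 tributyl(3-methylbut-2-en-1-yl)stannane
Product: 14 8-hydroxy-2,2-dimethyl-5-(3-methylbut-2-en-1-yl)-2H-chromene-6-carbaldehyde
Conditions: Pd(PPh3)4 (5 mol %), DMF, 100 °C
Reagents that add atoms: none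
Why: Stille coupling, in which the ortho formyl group speeds oxidative addition of the flanked C–Br bond to zerovalent palladium and reductive elimination at the less substituted allyl terminus should give the linear prenyl group, the free phenol, aldehyde and chromene being inert under these neutral conditions.

Step 8
Reactants: 14 8-hydroxy-2,2-dimethyl-5-(3-methylbut-2-en-1-yl)-2H-chromene-6-carbaldehyde
Product: 15 2,2-dimethyl-5-(3-methylbut-2-en-1-yl)-8-(prop-2-en-1-yloxy)-2H-chromene-6-carbaldehyde
Conditions: allyl bromide (1.2 equiv), K2CO3, DMF, rt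
Reagents that add atoms: allyl bromide (3-bromoprop-1-ene), C=CCBr
Why: Williamson etherification of the only hydroxyl, placed after the palladium step so that the allyl ether does not meet zerovalent palladium before the final deprotection.

Step 9
Reactants: 15 2,2-dimethyl-5-(3-methylbut-2-en-1-yl)-8-(prop-2-en-1-yloxy)-2H-chromene-6-carbaldehyde; 16 nitromethane
Product: 18 (E)-2,2-dimethyl-5-(3-methylbut-2-en-1-yl)-6-(2-nitroethenyl)-8-(prop-2-en-1-yloxy)-2H-chromene, via nitro alcohol 17 (not isolated)
Conditions: NH4OAc, MeNO2 (solvent), 90 °C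
Reagents that add atoms: none
Why: Henry condensation, in which ammonium acetate mediates nitroaldol addition to 17 and dehydration under thermodynamic control should give the E nitroalkene conjugated with ring B, leaving no stereocentre.

**Annulation and end game**

Step 10
Reactants: 6 2-hydroxy-3-(2-methylbut-3-en-2-yl)-4,6-bis(prop-2-en-1-yloxy)benzaldehyde; 18 (E)-2,2-dimethyl-5-(3-methylbut-2-en-1-yl)-6-(2-nitroethenyl)-8-(prop-2-en-1-yloxy)-2H-chromene
Product: 21 racemic 2-ArB-8-(2-methylbut-3-en-2-yl)-3-nitro-5,7-bis(prop-2-en-1-yloxy)-2H-chromene, via oxa-Michael adduct 19 (not isolated), via nitro alcohol 20 (not isolated)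
Conditions: DABCO (0.5 equiv), 4 Å MS, MeCN, 50 °C
Reagents that add atoms: none
Why: DABCO generates the phenoxide of 6, which adds to the β-carbon of nitroalkene 18 (O1–C2) to give the nitronate of 19; this carbon nucleophile attacks the neighbouring formyl group (C3–C4) to give nitro alcohol 20, and E1cB loss of water gives 21 and pulls the reversible steps forward. The closest known reaction type is the amine-mediated oxa-Michael/Henry condensation of salicylaldehydes with β-nitrostyrenes to 2-aryl-3-nitro-2H-chromenes. The pyran ring closes by a 6-exo-trig nitroaldol attack of the nitronate carbon on the formyl carbon. The new stereocentre at C2 is set without control and is racemic, which is of no consequence because C2 becomes trigonal in step 11. The step needs the O–C bond to come from the hydroxyl next to the 1,1-dimethylallyl carbon, which is secured because that hydroxyl is the only free one in 6, and the aldehyde has no enolisable position, so no other condensation mode is open.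

Step 11
Reactants: 21 racemic 2-ArB-8-(2-methylbut-3-en-2-yl)-3-nitro-5,7-bis(prop-2-en-1-yloxy)-2H-chromene
Product: 25 3-hydroxy-2-ArB-8-(2-methylbut-3-en-2-yl)-5,7-bis(prop-2-en-1-yloxy)-4H-chromen-4-one, via nitro epoxide 22 (not isolated), via 4-hydroxy-3-ketone 23 (not isolated), via flavanonol 24 (not isolated)
Conditions: 30% aq. H2O2 (excess), NaOH, MeOH/THF, 0 °C to rt
Reagents that add atoms: hydrogen peroxide, OO; sodium hydroxide, [Na+].[OH-]
Why: Nucleophilic epoxidation of the nitroalkene by hydroperoxide should give 22, hydroxide should open it at benzylic C4 while the C3 alkoxide expels nitrite to give ketol 23, which should equilibrate through its enediol to flavanonol 24 and be dehydrogenated by the excess alkaline peroxide (as in the Algar–Flynn–Oyamada flavonol synthesis) to the aromatic pyranone, removing the C2 stereocentre; isolated alkenes and allyl ethers do not react with hydroperoxide anion.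

Step 12
Reactants: 25 3-hydroxy-2-ArB-8-(2-methylbut-3-en-2-yl)-5,7-bis(prop-2-en-1-yloxy)-4H-chromen-4-one
Product: 26 broussoflavonol D
Conditions: Pd(PPh3)4 (10 mol %), morpholine (excess), THF, rt, argon
Reagents that add atoms: none
Why: Tsuji–Trost-type deallylation, in which zerovalent palladium ionises the three aryl allyl ethers to π-allyl complexes that morpholine captures, while the chromene C2–O bond (lying near the nodal plane of the ring alkene) and the unactivated prenyl and 1,1-dimethylallyl groups should not ionise, and no acid is used.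

**Compound list**

1 | 2,4,6-trihydroxybenzaldehyde | O=Cc1c(O)cc(O)cc1O | starting material
2 | prenyl bromide (1-bromo-3-methylbut-2-ene) | CC(C)=CCBr | starting material
3 | 2,6-dihydroxy-4-[(3-methylbut-2-en-1-yl)oxy]benzaldehyde | O=Cc1c(O)cc(OCC=C(C)C)cc1O | intermediate
4 | racemic 2,6-dihydroxy-3-(2-methylbut-3-en-2-yl)-4-oxocyclohexa-1,5-diene-1-carbaldehyde (ortho-dienone) | O=CC1=C(O)C(C(C)(C)C=C)C(=O)C=C1O | intermediate (not isolated)
5 | 2,4,6-trihydroxy-3-(2-methylbut-3-en-2-yl)benzaldehyde | C=CC(C)(C)c1c(O)cc(O)c(C=O)c1O | intermediate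
6 | 2-hydroxy-3-(2-methylbut-3-en-2-yl)-4,6-bis(prop-2-en-1-yloxy)benzaldehyde | C=CC(C)(C)c1c(O)c(C=O)c(OCC=C)cc1OCC=C | intermediate
7 | 2-bromo-4,5-dimethoxybenzaldehyde | COc1cc(Br)c(C=O)cc1OC | starting material
8 | 2-bromo-4,5-dihydroxybenzaldehyde | Oc1cc(Br)c(C=O)cc1O | intermediate
9 | 3-chloro-3-methylbut-1-yne | C#CC(C)(C)Cl | starting material
10 | 2-bromo-5-hydroxy-4-[(2-methylbut-3-yn-2-yl)oxy]benzaldehyde | O=Cc1cc(O)c(OC(C)(C)C#C)cc1Br | intermediate
11 | 2-bromo-4,5-dihydroxy-3-(3-methylbuta-1,2-dien-1-yl)benzaldehyde (allenylphenol) | O=Cc1cc(O)c(O)c(C=C=C(C)C)c1Br | intermediate (not isolated)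
12 | 5-bromo-8-hydroxy-2,2-dimethyl-2H-chromene-6-carbaldehyde | O=Cc1cc(O)c2OC(C)(C)C=Cc2c1Br | intermediate
13 | tributyl(3-methylbut-2-en-1-yl)stannane | CCCC[Sn](CCCC)(CCCC)CC=C(C)C | starting material
14 | 8-hydroxy-2,2-dimethyl-5-(3-methylbut-2-en-1-yl)-2H-chromene-6-carbaldehyde | O=Cc1cc(O)c2OC(C)(C)C=Cc2c1CC=C(C)C | intermediate
15 | 2,2-dimethyl-5-(3-methylbut-2-en-1-yl)-8-(prop-2-en-1-yloxy)-2H-chromene-6-carbaldehyde | O=Cc1cc(OCC=C)c2OC(C)(C)C=Cc2c1CC=C(C)C | intermediate
16 | nitromethane | C[N+](=O)[O-] | starting material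
17 | racemic 1-ArB-2-nitroethan-1-ol | OC(C[N+](=O)[O-])c1cc(OCC=C)c2OC(C)(C)C=Cc2c1CC=C(C)C | intermediate (not isolated)
18 | (E)-2,2-dimethyl-5-(3-methylbut-2-en-1-yl)-6-(2-nitroethenyl)-8-(prop-2-en-1-yloxy)-2H-chromene | [O-][N+](=O)/C=C/c1cc(OCC=C)c2OC(C)(C)C=Cc2c1CC=C(C)C | intermediate
19 | racemic 2-(1-ArB-2-nitroethoxy)-3-(2-methylbut-3-en-2-yl)-4,6-bis(prop-2-en-1-yloxy)benzaldehyde (oxa-Michael adduct) | C=CC(C)(C)c1c(OCC=C)cc(OCC=C)c(C=O)c1OC(C[N+](=O)[O-])c1cc(OCC=C)c2OC(C)(C)C=Cc2c1CC=C(C)C | intermediate (not isolated)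
20 | 2-ArB-8-(2-methylbut-3-en-2-yl)-3-nitro-5,7-bis(prop-2-en-1-yloxy)-3,4-dihydro-2H-chromen-4-ol (racemic, mixture of diastereomers) | C=CC(C)(C)c1c(OCC=C)cc(OCC=C)c2c1OC(c1cc(OCC=C)c3OC(C)(C)C=Cc3c1CC=C(C)C)C([N+](=O)[O-])C2O | intermediate (not isolated)
21 | racemic 2-ArB-8-(2-methylbut-3-en-2-yl)-3-nitro-5,7-bis(prop-2-en-1-yloxy)-2H-chromene | C=CC(C)(C)c1c(OCC=C)cc(OCC=C)c2c1OC(c1cc(OCC=C)c3OC(C)(C)C=Cc3c1CC=C(C)C)C([N+](=O)[O-])=C2 | intermediate
22 | 3,4-epoxide of 21: 2-ArB-3,4-epoxy-8-(2-methylbut-3-en-2-yl)-3-nitro-5,7-bis(prop-2-en-1-yloxy)chromane (racemic, mixture of diastereomers) | C=CC(C)(C)c1c(OCC=C)cc(OCC=C)c2c1OC(c1cc(OCC=C)c3OC(C)(C)C=Cc3c1CC=C(C)C)C1([N+](=O)[O-])OC21 | intermediate (not isolated)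
23 | 2-ArB-4-hydroxy-8-(2-methylbut-3-en-2-yl)-5,7-bis(prop-2-en-1-yloxy)-2H-chromen-3(4H)-one (racemic, mixture of diastereomers) | C=CC(C)(C)c1c(OCC=C)cc(OCC=C)c2c1OC(c1cc(OCC=C)c3OC(C)(C)C=Cc3c1CC=C(C)C)C(=O)C2O | intermediate (not isolated)
24 | 2-ArB-3-hydroxy-8-(2-methylbut-3-en-2-yl)-5,7-bis(prop-2-en-1-yloxy)-2,3-dihydro-4H-chromen-4-one (flavanonol; racemic, mixture of diastereomers) | C=CC(C)(C)c1c(OCC=C)cc(OCC=C)c2c1OC(c1cc(OCC=C)c3OC(C)(C)C=Cc3c1CC=C(C)C)C(O)C2=O | intermediate (not isolated)
25 | 3-hydroxy-2-ArB-8-(2-methylbut-3-en-2-yl)-5,7-bis(prop-2-en-1-yloxy)-4H-chromen-4-one | C=CC(C)(C)c1c(OCC=C)cc(OCC=C)c2c(=O)c(O)c(-c3cc(OCC=C)c4OC(C)(C)C=Cc4c3CC=C(C)C)oc12 | intermediate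
26 | broussoflavonol D: 3,5,7-trihydroxy-2-[8-hydroxy-2,2-dimethyl-5-(3-methylbut-2-en-1-yl)-2H-chromen-6-yl]-8-(2-methylbut-3-en-2-yl)-4H-chromen-4-one | C=CC(C)(C)c1c(O)cc(O)c2c(=O)c(O)c(-c3cc(O)c4c(c3CC=C(C)C)C=CC(C)(C)O4)oc12 | target

**Totals**

Total step count: 12. Longest linear sequence: 9 steps (steps 4 to 12, from 7 to 26).

**Steps most likely to fail**

Step 10. The phenoxide is flanked by the formyl group and a quaternary carbon, and the nitroalkene carries an ortho prenyl group on its aryl ring. The conjugate addition may therefore be slow and reversible, and base-induced oligomerisation of the nitroalkene may win. The fallback installs the tert-alkyl group after ring C is built and sets out from 3 and 18. Mono-allylation of 3 (allyl bromide, one equivalent, K2CO3, acetone) should give 2-hydroxy-4-[(3-methylbut-2-en-1-yl)oxy]-6-(prop-2-en-1-yloxy)benzaldehyde F1, whose free hydroxyl has only a ring hydrogen as its second neighbour. The same DABCO annulation with 18 should give racemic 2-ArB-7-[(3-methylbut-2-en-1-yl)oxy]-3-nitro-5-(prop-2-en-1-yloxy)-2H-chromene F2. Alkaline H2O2 as in step 11 should give 3-hydroxy-2-ArB-7-[(3-methylbut-2-en-1-yl)oxy]-5-(prop-2-en-1-yloxy)-4H-chromen-4-one F3. Aromatic Claisen rearrangement of the 7-prenyl ether (PhNEt2, 160 °C, below the onset of allyl aryl ether rearrangement) is expected to go to C8 in a 5-O-alkylated chromen-4-one and give 3,7-dihydroxy-2-ArB-8-(2-methylbut-3-en-2-yl)-5-(prop-2-en-1-yloxy)-4H-chromen-4-one F4. Deallylation as in step 12 returns to the route at 26.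

Step 11. The cascade may stall at the epoxide or at the flavanonol, or excess peroxide may cleave ring C of the flavonol oxidatively. The fallback is a staged sequence with isolation, in which peroxide is used only for the epoxidation; it sets out from 21. tert-Butyl hydroperoxide and DBU in THF at 0 °C should give nitro epoxide 22 as an isolated compound. Aqueous NaHCO3 in THF should open it with loss of nitrite, and Et3N should equilibrate ketol 23 to flavanonol 24, which is isolated. O2 with K2CO3 in DMF at rt should dehydrogenate 24 and return to the route at 25. No compound outside the list is made (F0).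

Step 7. Coupling at a bromide flanked on both sides may be slow, and allylic transposition during transmetalation or reductive elimination would deliver the 1,1-dimethylallyl isomer. The fallback builds the prenyl group in two operations and sets out from 12. Stille coupling with allyltributylstannane (Pd(PPh3)4, DMF, 90 °C), which has no regiochemical ambiguity, should give 8-hydroxy-2,2-dimethyl-5-(prop-2-en-1-yl)-2H-chromene-6-carbaldehyde F5. Olefin cross-metathesis with 2-methylbut-2-ene (second-generation Grubbs catalyst, CH2Cl2, 40 °C) should convert the allyl into the prenyl group and return to the route at 14.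

Further compounds
F1 | step 10 | 2-hydroxy-4-[(3-methylbut-2-en-1-yl)oxy]-6-(prop-2-en-1-yloxy)benzaldehyde | O=Cc1c(O)cc(OCC=C(C)C)cc1OCC=C
F2 | step 10 | racemic 2-ArB-7-[(3-methylbut-2-en-1-yl)oxy]-3-nitro-5-(prop-2-en-1-yloxy)-2H-chromene | CC(C)=CCOc1cc(OCC=C)c2C=C([N+](=O)[O-])C(c3cc(OCC=C)c4OC(C)(C)C=Cc4c3CC=C(C)C)Oc2c1
F3 | step 10 | 3-hydroxy-2-ArB-7-[(3-methylbut-2-en-1-yl)oxy]-5-(prop-2-en-1-yloxy)-4H-chromen-4-one | CC(C)=CCOc1cc(OCC=C)c2c(=O)c(O)c(-c3cc(OCC=C)c4OC(C)(C)C=Cc4c3CC=C(C)C)oc2c1
F4 | step 10 | 3,7-dihydroxy-2-ArB-8-(2-methylbut-3-en-2-yl)-5-(prop-2-en-1-yloxy)-4H-chromen-4-one | C=CC(C)(C)c1c(O)cc(OCC=C)c2c(=O)c(O)c(-c3cc(OCC=C)c4OC(C)(C)C=Cc4c3CC=C(C)C)oc12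
F0 | step 11 | none | none
F5 | step 7 | 8-hydroxy-2,2-dimethyl-5-(prop-2-en-1-yl)-2H-chromene-6-carbaldehyde | O=Cc1cc(O)c2OC(C)(C)C=Cc2c1CC=C
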